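**Plan**
- Retrosynthetic cuts, in order: the two ring A O–benzyl bonds; ring B bonds C1'–C2' and C5'–C6'; the aryl ester C(=O)–O bond; then, on ring A, the central C–O bond (made from C–I), the C–I bond and the C–acetyl bond, back to olivetol.
- Enabling feature: ring B is a benzoate with C1' carboxyl, C2' OMe, C3' H, C4' OH, C5' H and C6' propyl. C2'–C5', with its methyl ether and free hydroxyl already told apart, maps onto 1,1-dimethoxy-3-silyloxybutadiene; C1' and C6' map onto the triple bond of a hex-2-ynoate.
- Forward: ring A is taken ready-made from olivetol (acetylation, iodination between the hydroxyls, benzylation, hydroxylation), and its hindered central phenol is esterified with the slim hex-2-ynoic acid.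
- The diene is made in two steps from 1,1-dimethoxyethene; ring B, the only ring formed, is then grown on the ester by [4+2] cycloaddition and aromatisation, and hydrogenolysis ends the route.
- Stereochemistry: the target has no stereocentre and no stereogenic double bond, so nothing has to be set.

Key step: step 8

Remark: the target is achiral (two planar arenes joined by an ester), so it is prepared as the single compound drawn and no enantiocontrol is needed.

**Step 1**
Reactants: 1 olivetol (5-pentylbenzene-1,3-diol)
Product: 3 1-(2,4-dihydroxy-6-pentylphenyl)ethan-1-one, via ketiminium chloride 2 (not isolated)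
Conditions: MeCN, ZnCl2, HCl (g), Et2O, 0 °C to rt; then H2O, reflux
Reagents that add atoms: acetonitrile CC#N; water O
Why: Houben–Hoesch acylation, in which the nitrilium species attacks the resorcinol para to one hydroxyl and ortho to the other (the classical orcinol-to-orcacetophenone selectivity), and hydrolysis of the ketiminium salt should give the mono-C-acetyl compound without O-acylation.

**Step 2**
Reactants: 3 1-(2,4-dihydroxy-6-pentylphenyl)ethan-1-one
Product: 4 1-(2,4-dihydroxy-3-iodo-6-pentylphenyl)ethan-1-one
Conditions: I2 (0.4 equiv), HIO3 (0.2 equiv), EtOH/H2O, 35 °C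
Reagents that add atoms: iodine II; iodic acid OI(=O)=O
Why: Electrophilic aromatic iodination with I2/HIO3, which on 2,4-dihydroxyaryl ketones goes to the carbon between the two hydroxyls; the other open position is additionally shielded by the pentyl chain, and the limited iodine charge should suppress di-iodination.

**Step 3**
Reactants: 4 1-(2,4-dihydroxy-3-iodo-6-pentylphenyl)ethan-1-one
Product: 5 1-[2,4-bis(benzyloxy)-3-iodo-6-pentylphenyl]ethan-1-one
Conditions: BnBr, K2CO3, DMF, 60 °C
Reagents that add atoms: benzyl bromide BrCc1ccccc1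
Why: Williamson ether synthesis; the acetyl group is twisted out of plane by its two ortho neighbours, which weakens the chelate of the 2-hydroxyl, so both phenols should alkylate under warm carbonate/DMF conditions.

**Step 4**
Reactants: 5 1-[2,4-bis(benzyloxy)-3-iodo-6-pentylphenyl]ethan-1-one
Product: 6 1-[2,4-bis(benzyloxy)-3-hydroxy-6-pentylphenyl]ethan-1-one
Conditions: tBuBrettPhos Pd G3 (cat.), KOH, 1,4-dioxane/H2O, 80 °C, argon; then aq. HCl
Reagents that add atoms: potassium hydroxide [K+].[OH-]
Why: Palladium-catalysed hydroxylation of an aryl halide (Buchwald-type C–O coupling with hydroxide); bulky biaryl phosphines are known to carry di-ortho-substituted aryl halides through C–O reductive elimination, and the hindered, twisted methyl ketone should resist aldol chemistry in the aqueous base.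

**Step 5**
Reactants: 6 1-[2,4-bis(benzyloxy)-3-hydroxy-6-pentylphenyl]ethan-1-one; 7 hex-2-ynoic acid
Product: 8 3-acetyl-2,6-bis(benzyloxy)-4-pentylphenyl hex-2-ynoate
Conditions: DCC, DMAP (cat.), CH2Cl2, 0 °C to rt
Reagents that add atoms: none
Why: Steglich esterification; the phenol sits between two benzyloxy groups, but the acyl donor has only a linear sp carbon next to its carbonyl, so acyl transfer should be sterically easy, and little DMAP at low temperature avoids isomerisation to the allenoate.

**Step 6**
Reactants: 9 1,1-dimethoxyethene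
Product: 10 4,4-dimethoxybut-3-en-2-one
Conditions: AcCl, Et3N, Et2O, 0 °C to rt
Reagents that add atoms: acetyl chloride CC(Cl)=O
Why: C-acylation of a ketene acetal by an acid chloride; the nucleophilic CH2 carbon attacks acetyl chloride and triethylamine takes up the hydrogen chloride, which should give the push–pull enone.

**Step 7**
Reactants: 10 4,4-dimethoxybut-3-en-2-one
Product: 11 1,1-dimethoxy-3-(trimethylsilyloxy)buta-1,3-diene
Conditions: TMSCl, Et3N, ZnCl2 (cat.), toluene, 40 °C; filtration, distillation
Reagents that add atoms: chlorotrimethylsilane C[Si](C)(C)Cl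
Why: Silyl enol ether formation under Danishefsky-type conditions; the methyl group is the only enolisable position, so O-silylation of its enolate should give the 3-silyloxy diene, to be handled with exclusion of moisture.

**Step 8**
Reactants: 8 3-acetyl-2,6-bis(benzyloxy)-4-pentylphenyl hex-2-ynoate; 11 1,1-dimethoxy-3-(trimethylsilyloxy)buta-1,3-diene
Product: 14 3-acetyl-2,6-bis(benzyloxy)-4-pentylphenyl 4-hydroxy-2-methoxy-6-propylbenzoate, via cyclohexadiene cycloadduct 12 (not isolated), via aryl trimethylsilyl ether 13 (not isolated)
Conditions: 11 (3 equiv), xylene, 140 °C, sealed tube; then 1 M HCl, THF, rt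
Reagents that add atoms: none
Why: The electron-rich diene 11 should add across the electron-poor triple bond of 8 in a concerted, asynchronous thermal Diels–Alder reaction to give cyclohexa-1,4-diene 12, which aromatises by 1,4-elimination of methanol (methoxide from C2', hydrogen from C5') to silyl ether 13, and dilute acid then frees the 4'-hydroxyl. The closest known reaction type is the benzannulation of this same diene with 2-alkynoate esters to 6-alkyl-4-hydroxy-2-methoxybenzoates. Ring B is closed intermolecularly by the [4+2] event itself, which forms C5'–C6' and C1'–C2' together as a six-membered carbocycle. No stereocentre is created, since 12 has none and the product is aromatic. The step needs regioselectivity (methoxy ortho and hydroxyl para to the carboxyl), which is secured by polarity matching: the CH2 terminus of the diene carries the largest HOMO coefficient and bonds to the propyl-bearing β-carbon of the ynoate, while the dimethoxy carbon bonds to the α-carbon. It also needs chemoselectivity, which follows from the absence of a Lewis acid (the acetyl and benzyl ethers stay inert) and from the blocked ortho positions of ring A (no hydroarylation to a coumarin).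

**Step 9**
Reactants: 14 3-acetyl-2,6-bis(benzyloxy)-4-pentylphenyl 4-hydroxy-2-methoxy-6-propylbenzoate
Product: 15 3-acetyl-2,6-dihydroxy-4-pentylphenyl 4-hydroxy-2-methoxy-6-propylbenzoate (target)
Conditions: H2 (1 atm), 10% Pd/C, EtOAc, rt
Reagents that add atoms: none
Why: Catalytic hydrogenolysis of aryl benzyl ethers under neutral conditions, which should leave the hindered aryl ester (no base, so no acyl migration), the methyl ether and the di-ortho-substituted aryl ketone untouched if the reaction is stopped after uptake of two equivalents of hydrogen.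

**Compound list**
1 | olivetol (5-pentylbenzene-1,3-diol) | CCCCCc1cc(O)cc(O)c1 | starting material
2 | 1-(2,4-dihydroxy-6-pentylphenyl)ethan-1-iminium chloride | CCCCCc1cc(O)cc(O)c1C(C)=[NH2+].[Cl-] | intermediate (not isolated)
3 | 1-(2,4-dihydroxy-6-pentylphenyl)ethan-1-one | CCCCCc1cc(O)cc(O)c1C(C)=O | intermediate
4 | 1-(2,4-dihydroxy-3-iodo-6-pentylphenyl)ethan-1-one | CCCCCc1cc(O)c(I)c(O)c1C(C)=O | intermediate
5 | 1-[2,4-bis(benzyloxy)-3-iodo-6-pentylphenyl]ethan-1-one | CCCCCc1cc(OCc2ccccc2)c(I)c(OCc2ccccc2)c1C(C)=O | intermediate
6 | 1-[2,4-bis(benzyloxy)-3-hydroxy-6-pentylphenyl]ethan-1-one | CCCCCc1cc(OCc2ccccc2)c(O)c(OCc2ccccc2)c1C(C)=O | intermediate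
7 | hex-2-ynoic acid | CCCC#CC(=O)O | starting material
8 | 3-acetyl-2,6-bis(benzyloxy)-4-pentylphenyl hex-2-ynoate | CCCC#CC(=O)Oc1c(OCc2ccccc2)cc(CCCCC)c(C(C)=O)c1OCc1ccccc1 | intermediate
9 | 1,1-dimethoxyethene | C=C(OC)OC | starting material
10 | 4,4-dimethoxybut-3-en-2-one | CC(=O)C=C(OC)OC | intermediate
11 | 1,1-dimethoxy-3-(trimethylsilyloxy)buta-1,3-diene | COC(OC)=CC(=C)O[Si](C)(C)C | intermediate
12 | 3-acetyl-2,6-bis(benzyloxy)-4-pentylphenyl 6,6-dimethoxy-2-propyl-4-(trimethylsilyloxy)cyclohexa-1,4-diene-1-carboxylate | CCCC1=C(C(=O)Oc2c(OCc3ccccc3)cc(CCCCC)c(C(C)=O)c2OCc2ccccc2)C(OC)(OC)C=C(O[Si](C)(C)C)C1 | intermediate (not isolated)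
13 | 3-acetyl-2,6-bis(benzyloxy)-4-pentylphenyl 2-methoxy-6-propyl-4-(trimethylsilyloxy)benzoate | CCCCCc1cc(OCc2ccccc2)c(OC(=O)c2c(CCC)cc(O[Si](C)(C)C)cc2OC)c(OCc2ccccc2)c1C(C)=O | intermediate (not isolated)
14 | 3-acetyl-2,6-bis(benzyloxy)-4-pentylphenyl 4-hydroxy-2-methoxy-6-propylbenzoate | CCCCCc1cc(OCc2ccccc2)c(OC(=O)c2c(CCC)cc(O)cc2OC)c(OCc2ccccc2)c1C(C)=O | intermediate
15 | 3-acetyl-2,6-dihydroxy-4-pentylphenyl 4-hydroxy-2-methoxy-6-propylbenzoate | CCCCCc1cc(O)c(OC(=O)c2c(CCC)cc(O)cc2OC)c(O)c1C(C)=O | target

**Step count**
Total steps: 9. Longest linear sequence: 7 steps (steps 1–5, 8, 9); steps 6–7 form the convergent diene branch.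

**Steps most likely to fail**

Step 8. The cycloaddition to the β-propyl ynoate may be slower than thermal decomposition or desilylation of the diene, so that conversion stalls. The fallback raises the reactivity of the dienophile by using the allenoate isomer, which forms the same two ring B bonds. It sets out from 6. Jones oxidation of commercial hex-3-yn-1-ol would give hex-3-ynoic acid F1. Carbodiimide esterification of 6 with it would give 3-acetyl-2,6-bis(benzyloxy)-4-pentylphenyl hex-3-ynoate F2. Triethylamine in CH2Cl2 should isomerise this to the racemic 3-acetyl-2,6-bis(benzyloxy)-4-pentylphenyl hexa-2,3-dienoate F3. Its α,β-double bond is a stronger dienophile and should take up diene 11 in toluene at about 80 °C with the same polarity matching, giving 3-acetyl-2,6-bis(benzyloxy)-4-pentylphenyl 2,2-dimethoxy-6-propylidene-4-(trimethylsilyloxy)cyclohex-3-ene-1-carboxylate F4 as an isomer mixture. Loss of methanol and shift of the exocyclic double bond into the ring should bring the route back at 13, whose acid work-up gives 14 as in step 8.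

Step 4. Hydrodeiodination, a stalled C–O reductive elimination at the di-ortho-substituted palladium centre, or base-induced condensation at the acetyl group may erode the hydroxylation. The fallback splits the transformation into C–B formation and oxidation. It sets out from 5. Miyaura borylation (B2pin2, Pd/SPhos, KOAc, dioxane, 90 °C) would give 1-[2,4-bis(benzyloxy)-6-pentyl-3-(4,4,5,5-tetramethyl-1,3,2-dioxaborolan-2-yl)phenyl]ethan-1-one F5. Oxidation with H2O2/NaOH in THF at 0 °C and acidification should then return the route at 6.

Step 2. Iodination may also occur at the ring carbon next to the pentyl chain, or twice, giving mixtures that are hard to separate. The fallback fixes the position of the iodine by directed ortho-metalation instead of electrophilic selectivity. It sets out from 1. Benzylation (BnBr, K2CO3, DMF) would give 1,3-bis(benzyloxy)-5-pentylbenzene F6. Treatment with n-BuLi in THF at 0 °C should deprotonate the carbon between the two ether oxygens to give [2,6-bis(benzyloxy)-4-pentylphenyl]lithium F7, and an iodine quench would give 1,3-bis(benzyloxy)-2-iodo-5-pentylbenzene F8. Friedel–Crafts acetylation (AcCl, SnCl4, CH2Cl2, −20 °C) at one of the two equivalent free ring positions should then return the route at 5.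

**Further compounds**
F1 | step 8 | hex-3-ynoic acid | CCC#CCC(=O)O
F2 | step 8 | 3-acetyl-2,6-bis(benzyloxy)-4-pentylphenyl hex-3-ynoate | CCC#CCC(=O)Oc1c(OCc2ccccc2)cc(CCCCC)c(C(C)=O)c1OCc1ccccc1
F3 | step 8 | 3-acetyl-2,6-bis(benzyloxy)-4-pentylphenyl hexa-2,3-dienoate (racemic allene) | CCC=C=CC(=O)Oc1c(OCc2ccccc2)cc(CCCCC)c(C(C)=O)c1OCc1ccccc1
F4 | step 8 | 3-acetyl-2,6-bis(benzyloxy)-4-pentylphenyl 2,2-dimethoxy-6-propylidene-4-(trimethylsilyloxy)cyclohex-3-ene-1-carboxylate (isomer mixture) | CCC=C1CC(O[Si](C)(C)C)=CC(OC)(OC)C1C(=O)Oc1c(OCc2ccccc2)cc(CCCCC)c(C(C)=O)c1OCc1ccccc1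
F5 | step 4 | 1-[2,4-bis(benzyloxy)-6-pentyl-3-(4,4,5,5-tetramethyl-1,3,2-dioxaborolan-2-yl)phenyl]ethan-1-one | CCCCCc1cc(OCc2ccccc2)c(B2OC(C)(C)C(C)(C)O2)c(OCc2ccccc2)c1C(C)=O
F6 | step 2 | 1,3-bis(benzyloxy)-5-pentylbenzene | CCCCCc1cc(OCc2ccccc2)cc(OCc2ccccc2)c1
F7 | step 2 | [2,6-bis(benzyloxy)-4-pentylphenyl]lithium | [Li]c1c(OCc2ccccc2)cc(CCCCC)cc1OCc1ccccc1
F8 | step 2 | 1,3-bis(benzyloxy)-2-iodo-5-pentylbenzene | CCCCCc1cc(OCc2ccccc2)c(I)c(OCc2ccccc2)c1
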